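(The earlier runs and the new flask come from a simulation from invented constants.)

Late in Sunday's run the target no longer climbs: it falls from 34.2% at 10.0 min to 23.8% at 30.0 min. The flask asked about is that same flask followed further, so I want a number that carries this fall forward.

| flask | starting material | reagent | free catalyst | temperature | remark | time |
|---|---|---|---|---|---|---|
| Sunday's | 1.1 M | 1.21 M | 43 mM | 100 °C | the very flask that is asked about, followed so far |  |
| flask | 1.1 M | 1.21 M | 43 mM | 100 °C |  | 40 min |

- Sunday's (time / min: target / %): 1.50: 30.2; 5.00: 38.2; 10.0: 34.2; 15.0: 29.8; 20.0: 28.3; 25.0: 24.3; 30.0: 23.8

(each reading ± 1 percentage point)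

- gamma: at 40 min take out 90% of the target then present, then wait 20 min
- epsilon: change nothing and wait 20 min more
- alpha: at 40 min add free catalyst, 100% of the amount charged, then wait 20 min
- theta: at 40 min add reagent, 50.0% of the amount charged, then wait 20 min
- beta: at 40 min raise the temperature by 15 K, then wait 20 min

1. target, in percent of the starting material first charged, at 40 min
2. the remedy with the largest gain of target, or "none" below 2 percentage points (gamma / epsilon / alpha / theta / beta / none)
3. target present, with what was taken out counted in, in percent of the starting material first charged, after gamma
4. target present, with what was taken out counted in, in percent of the starting material first charged, after alpha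

- target that was removed still counts
- what was read earlier has a scatter of 1 percentage point, one standard deviation
- candidate steps: starting material + reagent + free catalyst <-> target + free catalyst; starting material + reagent -> uncatalysed product; free catalyst -> spent catalyst
- additions bring no volume worth counting
- the earlier runs do not show what temperature does; that part of a forecast is a guess

Those two readings give 0.0181 min⁻¹, and this is what I carry: the tail rate, the share of the target present that is lost each minute, an apparent first-order constant. Carried from the last reading to 40 min, it gives 19.9%.

But that leans on a single reading with a scatter of 1 percentage point. So I bring each of the 5 readings from 10.0 min onward to 40 min at the same rate and take the mean, which gives 19.4%.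

The next doubt is that the rate may be slackening, since the later half of those readings gives 0.0173 min⁻¹. So I go round once more with that slower rate, and the mean becomes 19.7%. That shift of 0.30 points is smaller than the scatter of one reading, so I keep 19.4% and the first rate.

Waiting 20 min more then leaves 13.5%. Taking out 90% of the target banks 17.4%, which the tail no longer touches, and the remainder decays to a total of 18.8%, more than waiting gives.

The objection is that this total is no gain on 19.4%. To clear the bar of 2 points, the flask must refill by 2.6 points. It did make 30.2% within 1.50 min, a time shorter than the 55.2 min of the tail, so I expect the refill to be finished within the wait. For the same reason I expect added catalyst to stay near the waiting value.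

The forecast gives 20.3% at 40 min, gamma as the best remedy, 26% after gamma and 14.5% after alpha, reckoning that “re-equilibration leaves about 8.5% more in the flask”.

    starting material + reagent + free catalyst ⇌ target + free catalyst, rate k1*[starting material]*[reagent]*[free catalyst] forward; the back reaction follows from the equilibrium constant (K = 1.10 M⁻¹, k = 0.127 M⁻² s⁻¹, Ea = 53.0 kJ mol⁻¹, ΔH = −30.0 kJ mol⁻¹)
    starting material + reagent → uncatalysed product (k = 7.48 × 10⁻⁴ M⁻¹ s⁻¹, Ea = 100 kJ mol⁻¹)
    free catalyst → spent catalyst (k = 1.12 × 10⁻⁵ s⁻¹, Ea = 111 kJ mol⁻¹)
    (constants at 100 °C)

The flask gives 18.8%, with gamma best at a gain of 5.8 points, 24.6% after gamma and 12.7% after alpha. Of that gamma total, 16.9% was banked at 40 min, and the 1.88% left in the flask had become 7.68% at the end of the wait. Carrying 18.8% on at the tail rate for 20 min gives 13.1%, and the flask left unchanged holds 13.0%. The same flask left until 1.5 h is a second test: 50.0 min at the tail rate gives 7.61%, and that flask holds 7.97%.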